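**Plan**

1. Retrosynthetic cuts: C12–C13 (butenolide joined last by lactone-enolate alkylation); C8=C17, C9–H and C7–OH traced back to a 9-substituted 8-en-7-one; C9–C11 (Stork–Danheiser addition) and C7–C8 (intramolecular Claisen) open ring B; ring A is cut at C4–C5 by a retro-semipinacol to a cyclopentanol.
2. Enabling feature: in ring A the quaternary C4 lies between oxygenated C3 and ring-fusion carbon C5 and carries the C19 hydroxymethyl, i.e. the aldol array C3(=O)–C4(CH3)(CH2OH)–C5. This array forms when the ring bond C3–C5 of a 1-(2-methyloxiranyl)cyclopentanol (ring C1–C2–C3–C5–C10) shifts onto the epoxide carbon C4.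
3. Forward order: 3-methylcyclopentenone → 2,3-trans cyclopentanone → epoxy alcohol → ring A by one-carbon enlargement → ring B by Claisen closure onto the C10 acetyl → C9 arm, exocyclic methylene and C7–OH → butenolide → deprotection.
4. Stereochemistry: C10 by ligand-controlled Cu-catalysed conjugate addition; C5 by enolate alkylation anti to the silylvinyl group; C4 by hydroxyl-directed epoxidation followed by a stereospecific 1,2-shift with inversion; C3, C9 and C7 by axial hydride or proton delivery on the chair or trans-decalin.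

Key step: step 5

Remark: labdane numbering (C1–C20) is used for every intermediate, and the antipode of the chiral carbene ligand that delivers (R)-5 is taken to be available.

**Step 1**
Reactants: 1 3-methylcyclopent-2-en-1-one; 2 ethynyltrimethylsilane
Product: 5 (3R)-3-methyl-3-[1-(trimethylsilyl)ethenyl]-1-(trimethylsilyloxy)cyclopent-1-ene, via vinylalane 3 (not isolated), via aluminium enolate 4 (not isolated)
Conditions: 2, i-Bu2AlH, hexanes, 55 °C; then 1, Cu(OTf)2 (5 mol %), chiral sulfonate-bearing imidazolinium salt (NHC precursor, 5 mol %), THF, −78 to −15 °C; then Me3SiOTf, −78 to 0 °C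
Reagents that add atoms: trimethylsilyl trifluoromethanesulfonate C[Si](C)(C)OS(=O)(=O)C(F)(F)F; diisobutylaluminium hydride CC(C)C[AlH]CC(C)C (aluminium of 3 and 4 only)
Why: Hydroalumination places aluminium on the silicon-bearing alkyne carbon, the copper–carbene-catalysed asymmetric conjugate addition of such silyl-substituted vinylalanes to β-methyl cyclic enones sets the all-carbon quaternary centre C10 under ligand control, and the regiodefined aluminium enolate is trapped on oxygen by the silyl triflate.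

**Step 2**
Reactants: 5 (3R)-3-methyl-3-[1-(trimethylsilyl)ethenyl]-1-(trimethylsilyloxy)cyclopent-1-ene; 6 2-bromo-N-methoxy-N-methylacetamide
Product: 8 2-[(1S,2R)-2-methyl-5-oxo-2-[1-(trimethylsilyl)ethenyl]cyclopentyl]-N-methoxy-N-methylacetamide, via lithium enolate 7 (not isolated)
Conditions: MeLi, THF, 0 °C; then 6, DMPU, −78 to 0 °C
Reagents that add atoms: methyllithium [Li]C (lithium of 7 only)
Why: Methyllithium cleaves the O–Si bond to the regiodefined lithium enolate, which is C-alkylated (enolate alkylation) on the face opposite the bulky 1-silylvinyl group of the adjacent quaternary carbon, giving the 2,3-trans ketone that is also the thermodynamic C5 epimer.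

**Step 3**
Reactants: 8 2-[(1S,2R)-2-methyl-5-oxo-2-[1-(trimethylsilyl)ethenyl]cyclopentyl]-N-methoxy-N-methylacetamide; 9 isopropenylmagnesium bromide
Product: 10 2-[(1S,2R,5R)-5-hydroxy-2-methyl-5-(prop-1-en-2-yl)-2-[1-(trimethylsilyl)ethenyl]cyclopentyl]-N-methoxy-N-methylacetamide
Conditions: 9, LaCl3·2LiCl, THF, −78 °C; aq. NH4Cl at −78 °C
Reagents that add atoms: none
Why: The LaCl3·2LiCl-promoted Grignard 1,2-addition is faster at the ketone than at the Weinreb amide and suppresses enolisation, and the nucleophile enters anti to the C5 arm and the pseudo-axial C10 methyl, so that the new hydroxyl is cis to both.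

**Step 4**
Reactants: 10 2-[(1S,2R,5R)-5-hydroxy-2-methyl-5-(prop-1-en-2-yl)-2-[1-(trimethylsilyl)ethenyl]cyclopentyl]-N-methoxy-N-methylacetamide
Product: 11 2-[(1S,2R,5R)-5-hydroxy-2-methyl-5-[(2S)-2-methyloxiran-2-yl]-2-[1-(trimethylsilyl)ethenyl]cyclopentyl]-N-methoxy-N-methylacetamide
Conditions: VO(acac)2 (5 mol %), t-BuOOH (decane), CH2Cl2, 0 °C to rt
Reagents that add atoms: tert-butyl hydroperoxide CC(C)(C)OO
Why: Vanadium-catalysed hydroxyl-directed epoxidation touches only the allylic isopropenyl group, and in the vanadate transition state (O–C–C=C about 50°) the ring methylene C2 eclipses the alkene methyl (A(1,2) strain) while the branched C5 points away, which exposes the face leading to the (2S)-oxirane.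

**Step 5**
Reactants: 11 2-[(1S,2R,5R)-5-hydroxy-2-methyl-5-[(2S)-2-methyloxiran-2-yl]-2-[1-(trimethylsilyl)ethenyl]cyclopentyl]-N-methoxy-N-methylacetamide
Product: 12 2-[(1R,2R,6R)-2-(hydroxymethyl)-2,6-dimethyl-3-oxo-6-[1-(trimethylsilyl)ethenyl]cyclohexyl]-N-methoxy-N-methylacetamide
Conditions: BF3·OEt2, CH2Cl2, −78 to −40 °C; aq. NaHCO3
Reagents that add atoms: none
Why: BF3 coordinates the epoxide oxygen and, as the C4–O bond lengthens, the ring bond C3–C5 lying antiperiplanar to it shifts from C3 to C4 while the carbinol oxygen closes to the C3 carbonyl (semipinacol rearrangement of a tertiary 2,3-epoxy alcohol). The closest known reaction type is the Lewis-acid ring enlargement of 1-(oxiranyl)cycloalkanols to 2-(hydroxymethyl)cycloalkanones. No ring is closed by cyclisation: the five-membered ring C1–C2–C3–C5–C10 becomes six-membered ring A by insertion of C4 into the C3–C5 bond (1,2-alkyl shift). The new quaternary stereocentre C4 is formed with inversion at the epoxide carbon, so it is controlled by the oxirane configuration from step 4, and C5 migrates with retention. The step needs migration of C5 and not of C2 and no capture of the cationic centre: C5 is the more substituted carbon and is the group held anti to the breaking C–O bond when hydroxyl and epoxide oxygens are bridged, the 1-silylvinyl group could intervene only through an α-silyl cation, and the amide arm sits on the opposite ring face.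

**Step 6**
Reactants: 12 2-[(1R,2R,6R)-2-(hydroxymethyl)-2,6-dimethyl-3-oxo-6-[1-(trimethylsilyl)ethenyl]cyclohexyl]-N-methoxy-N-methylacetamide
Product: 13 2-[(1R,2R,3R,6R)-3-hydroxy-2-(hydroxymethyl)-2,6-dimethyl-6-[1-(trimethylsilyl)ethenyl]cyclohexyl]-N-methoxy-N-methylacetamide
Conditions: NaBH4, MeOH, −20 to 0 °C
Reagents that add atoms: none
Why: Borohydride reduction of the cyclohexanone by axial attack (only the axial hydrogens at C1 and C5 on that face) should give the equatorial C3 alcohol cis to the axial C19 hydroxymethyl, without reducing the Weinreb amide and before retro-aldol loss of formaldehyde can occur.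

**Step 7**
Reactants: 13 2-[(1R,2R,3R,6R)-3-hydroxy-2-(hydroxymethyl)-2,6-dimethyl-6-[1-(trimethylsilyl)ethenyl]cyclohexyl]-N-methoxy-N-methylacetamide
Product: 15 2-[(1R,2R,3R,6R)-6-acetyl-3-hydroxy-2-(hydroxymethyl)-2,6-dimethylcyclohexyl]-N-methoxy-N-methylacetamide, via epoxysilane 14 (not isolated)
Conditions: m-CPBA, NaHCO3, CH2Cl2, 0 °C to rt; then aq. HClO4, THF, rt
Reagents that add atoms: m-chloroperbenzoic acid OOC(=O)c1cccc(Cl)c1 (oxygen of 14 only); water O (carbonyl oxygen of 15)
Why: Peracid epoxidation of the vinylsilane followed by acid opening at the silicon-bearing carbon and Peterson-type loss of silanol unmasks the methyl ketone, the carbon that carried silicon becoming the C9 carbonyl.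

**Step 8**
Reactants: 15 2-[(1R,2R,3R,6R)-6-acetyl-3-hydroxy-2-(hydroxymethyl)-2,6-dimethylcyclohexyl]-N-methoxy-N-methylacetamide
Product: 16 3,19-O-isopropylidene acetal of 15
Conditions: Me2C(OMe)2, PPTS (cat.), CH2Cl2, rt
Reagents that add atoms: 2,2-dimethoxypropane COC(C)(C)OC
Why: The equatorial C3 hydroxyl and the axial C19 hydroxymethyl form the six-membered isopropylidene acetal by transacetalisation, which masks the 1,3-diol for the base and dissolving-metal steps.

**Step 9**
Reactants: 16 3,19-O-isopropylidene acetal of 15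
Product: 17 3,19-(isopropylidenedioxy)-4,10-dimethyl-trans-decalin-7,9-dione (labdane numbering)
Conditions: LiN(SiMe3)2 (2.5 equiv), THF, −78 to 0 °C; aq. NH4Cl
Reagents that add atoms: none
Why: The acetyl group can enolise only towards its methyl (C8), and this enolate acylates intramolecularly on the Weinreb amide (Claisen-type condensation) to close ring B as the trans-fused 1,3-diketone, whose deprotonation drives the reaction.

**Step 10**
Reactants: 17 3,19-(isopropylidenedioxy)-4,10-dimethyl-trans-decalin-7,9-dione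
Product: 18 7-methoxy-3,19-(isopropylidenedioxy)-4,10-dimethyl-trans-octal-7-en-9-one
Conditions: Me2SO4, K2CO3, acetone, rt
Reagents that add atoms: dimethyl sulfate COS(=O)(=O)OC
Why: O-Methylation of the dionate (vinylogous ester formation) should occur at the less hindered C7 oxygen, remote from the quaternary C10, as with 4,4-disubstituted cyclohexane-1,3-diones, leaving the C9 carbonyl for the next step.

**Step 11**
Reactants: 18 7-methoxy-3,19-(isopropylidenedioxy)-4,10-dimethyl-trans-octal-7-en-9-one; 19 (1,3-dioxolan-2-ylmethyl)magnesium bromide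
Product: 21 9-(1,3-dioxolan-2-ylmethyl)-3,19-(isopropylidenedioxy)-4,10-dimethyl-trans-octal-8-en-7-one, via carbinol adduct 20 (not isolated)
Conditions: 19, LaCl3·2LiCl, THF, 0 °C to rt; then 10% aq. citric acid, THF, 0 °C to rt
Reagents that add atoms: water O (C7 carbonyl oxygen of 21)
Why: Stork–Danheiser sequence, in which 1,2-addition to the non-enolisable C9 carbonyl and mild acid hydrolysis of the enol ether with loss of the tertiary hydroxyl transpose the enone, placing the carbonyl at C7 and the two-carbon arm (C11–C12) at C9.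

**Step 12**
Reactants: 21 9-(1,3-dioxolan-2-ylmethyl)-3,19-(isopropylidenedioxy)-4,10-dimethyl-trans-octal-8-en-7-one
Product: 23 8-(hydroxymethyl)-9-(1,3-dioxolan-2-ylmethyl)-3,19-(isopropylidenedioxy)-4,10-dimethyl-trans-decalin-7-one, via lithium enolate 22 (not isolated)
Conditions: Li, NH3(l)/THF, t-BuOH (1 equiv), −78 °C; isoprene; NH3 evaporated; then CH2O (gas), THF, −78 to −40 °C; aq. NH4Cl
Reagents that add atoms: formaldehyde C=O; lithium [Li] (in 22 only)
Why: Dissolving-metal reduction protonates the β-carbanion at C9 from the axial side opposite the C10 methyl (arm equatorial, C9–H anti to C20) and leaves the regiodefined C7–C8 lithium enolate, which monomeric formaldehyde hydroxymethylates at C8 (reductive aldol trapping).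

**Step 13**
Reactants: 23 8-(hydroxymethyl)-9-(1,3-dioxolan-2-ylmethyl)-3,19-(isopropylidenedioxy)-4,10-dimethyl-trans-decalin-7-one
Product: 25 8-methylidene-9-(1,3-dioxolan-2-ylmethyl)-3,19-(isopropylidenedioxy)-4,10-dimethyl-trans-decalin-7-one, via mesylate 24 (not isolated)
Conditions: MsCl, Et3N, CH2Cl2, 0 °C; then DBU, rt
Reagents that add atoms: methanesulfonyl chloride CS(=O)(=O)Cl (in 24 only)
Why: Mesylation of the primary alcohol and E1cB elimination through the C7 enolate give the exocyclic enone and erase the C8 stereocentre.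

**Step 14**
Reactants: 25 8-methylidene-9-(1,3-dioxolan-2-ylmethyl)-3,19-(isopropylidenedioxy)-4,10-dimethyl-trans-decalin-7-one
Product: 26 (7R)-8-methylidene-9-(1,3-dioxolan-2-ylmethyl)-3,19-(isopropylidenedioxy)-4,10-dimethyl-trans-decalin-7-ol
Conditions: NaBH4, CeCl3·7H2O, MeOH, −78 to −20 °C
Reagents that add atoms: none
Why: Luche reduction is 1,2-selective for the s-cis enone and the hydride enters axially past H5 and H9, which should give the equatorial C7 alcohol.

**Step 15**
Reactants: 26 (7R)-8-methylidene-9-(1,3-dioxolan-2-ylmethyl)-3,19-(isopropylidenedioxy)-4,10-dimethyl-trans-decalin-7-ol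
Product: 28 (7R)-9-(2-hydroxyethyl)-8-methylidene-3,19-(isopropylidenedioxy)-4,10-dimethyl-trans-decalin-7-ol, via aldehyde 27 (not isolated)
Conditions: PPTS, acetone/H2O, 45 °C; then NaBH4, MeOH, 0 °C
Reagents that add atoms: water O (aldehyde oxygen of 27)
Why: Acid-catalysed transacetalisation in wet acetone frees the C12 aldehyde while the isopropylidene acetal is maintained by the solvent, and borohydride then reduces the aldehyde to the primary alcohol.

**Step 16**
Reactants: 28 (7R)-9-(2-hydroxyethyl)-8-methylidene-3,19-(isopropylidenedioxy)-4,10-dimethyl-trans-decalin-7-ol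
Product: 29 (7R)-9-(2-iodoethyl)-8-methylidene-3,19-(isopropylidenedioxy)-4,10-dimethyl-trans-decalin-7-ol
Conditions: PPh3, I2, imidazole, CH2Cl2, 0 °C
Reagents that add atoms: iodine II
Why: Appel-type iodination should be much faster at the unhindered primary C12 alcohol than at the hindered secondary allylic C7 alcohol.

**Step 17**
Reactants: 30 3-bromodihydrofuran-2(3H)-one; 31 benzenethiol
Product: 32 3-(phenylsulfanyl)dihydrofuran-2(3H)-one
Conditions: Et3N, CH2Cl2, 0 °C to rt
Reagents that add atoms: none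
Why: SN2 displacement of the activated α-bromide by thiolate gives the sulfanyl lactone that serves as the butenolide α-anion equivalent.

**Step 18**
Reactants: 29 (7R)-9-(2-iodoethyl)-8-methylidene-3,19-(isopropylidenedioxy)-4,10-dimethyl-trans-decalin-7-ol; 32 3-(phenylsulfanyl)dihydrofuran-2(3H)-one
Product: 34 3-[2-(decalinyl)ethyl]-3-(phenylsulfanyl)dihydrofuran-2(3H)-one (C12–C13 coupled lactone), via lithium enolate 33 (not isolated)
Conditions: 32 (2.5 equiv), LiN(SiMe3)2, THF, −78 °C; then 29, DMPU, −78 to 0 °C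
Reagents that add atoms: lithium bis(trimethylsilyl)amide [Li]N([Si](C)(C)C)[Si](C)(C)C (lithium of 33 only)
Why: The sulfur-stabilised lactone enolate is too weakly basic to be quenched by the C7 hydroxyl and is alkylated by the primary iodide (enolate alkylation), joining C12 to C13 as an inconsequential mixture of C13 epimers.

**Step 19**
Reactants: 34 3-[2-(decalinyl)ethyl]-3-(phenylsulfanyl)dihydrofuran-2(3H)-one
Product: 36 3,19-O-isopropylidene-7-hydroxy-14-deoxyandrographolide, via sulfoxide 35 (not isolated)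
Conditions: m-CPBA (1.0 equiv), CH2Cl2, −78 °C; then toluene, NaHCO3, 110 °C
Reagents that add atoms: m-chloroperbenzoic acid OOC(=O)c1cccc(Cl)c1 (oxygen of 35 only)
Why: Sulfide oxidation at low temperature outpaces alkene epoxidation, and thermal syn-elimination of the sulfoxide (sulfoxide pyrolysis route to α-alkyl butenolides) introduces the C13=C14 double bond in conjugation with the lactone from either C13 epimer.

**Step 20**
Reactants: 36 3,19-O-isopropylidene-7-hydroxy-14-deoxyandrographolide
Product: 37 7-hydroxy-14-deoxyandrographolide (target)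
Conditions: AcOH/H2O (7:3), rt
Reagents that add atoms: none
Why: Mild aqueous acid hydrolyses the isopropylidene acetal without affecting the butenolide, the exocyclic alkene or the allylic alcohol.

**Compound list**

1 | 3-methylcyclopent-2-en-1-one | CC1=CC(=O)CC1 | starting material
2 | ethynyltrimethylsilane | C#C[Si](C)(C)C | starting material
3 | diisobutyl[1-(trimethylsilyl)ethenyl]aluminium | C=C([Si](C)(C)C)[Al](CC(C)C)CC(C)C | intermediate
4 | diisobutylaluminium (3R)-3-methyl-3-[1-(trimethylsilyl)ethenyl]cyclopent-1-en-1-olate | CC(C)C[Al](CC(C)C)OC1=C[C@@](C)(CC1)C(=C)[Si](C)(C)C | intermediate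
5 | (3R)-3-methyl-3-[1-(trimethylsilyl)ethenyl]-1-(trimethylsilyloxy)cyclopent-1-ene | C[Si](C)(C)OC1=C[C@@](C)(CC1)C(=C)[Si](C)(C)C | intermediate
6 | 2-bromo-N-methoxy-N-methylacetamide | CON(C)C(=O)CBr | starting material
7 | lithium (3R)-3-methyl-3-[1-(trimethylsilyl)ethenyl]cyclopent-1-en-1-olate | [Li]OC1=C[C@@](C)(CC1)C(=C)[Si](C)(C)C | intermediate
8 | 2-[(1S,2R)-2-methyl-5-oxo-2-[1-(trimethylsilyl)ethenyl]cyclopentyl]-N-methoxy-N-methylacetamide | O=C1CC[C@@](C)(C(=C)[Si](C)(C)C)[C@@H]1CC(=O)N(C)OC | intermediate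
9 | isopropenylmagnesium bromide | C=C(C)[Mg]Br | starting material
10 | 2-[(1S,2R,5R)-5-hydroxy-2-methyl-5-(prop-1-en-2-yl)-2-[1-(trimethylsilyl)ethenyl]cyclopentyl]-N-methoxy-N-methylacetamide | C=C(C)[C@@]1(O)CC[C@@](C)(C(=C)[Si](C)(C)C)[C@@H]1CC(=O)N(C)OC | intermediate
11 | 2-[(1S,2R,5R)-5-hydroxy-2-methyl-5-[(2S)-2-methyloxiran-2-yl]-2-[1-(trimethylsilyl)ethenyl]cyclopentyl]-N-methoxy-N-methylacetamide | C[C@]1(CO1)[C@@]2(O)CC[C@@](C)(C(=C)[Si](C)(C)C)[C@@H]2CC(=O)N(C)OC | intermediate
12 | 2-[(1R,2R,6R)-2-(hydroxymethyl)-2,6-dimethyl-3-oxo-6-[1-(trimethylsilyl)ethenyl]cyclohexyl]-N-methoxy-N-methylacetamide (ring A ketone) | CON(C)C(=O)C[C@@H]1[C@](C)(CO)C(=O)CC[C@@]1(C)C(=C)[Si](C)(C)C | intermediate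
13 | 2-[(1R,2R,3R,6R)-3-hydroxy-2-(hydroxymethyl)-2,6-dimethyl-6-[1-(trimethylsilyl)ethenyl]cyclohexyl]-N-methoxy-N-methylacetamide | CON(C)C(=O)C[C@@H]1[C@](C)(CO)[C@H](O)CC[C@@]1(C)C(=C)[Si](C)(C)C | intermediate
14 | epoxysilane of 13 (2-(trimethylsilyl)oxiran-2-yl group on C10, both oxirane epimers) | CON(C)C(=O)C[C@@H]1[C@](C)(CO)[C@H](O)CC[C@@]1(C)C2(CO2)[Si](C)(C)C | intermediate
15 | 2-[(1R,2R,3R,6R)-6-acetyl-3-hydroxy-2-(hydroxymethyl)-2,6-dimethylcyclohexyl]-N-methoxy-N-methylacetamide | CON(C)C(=O)C[C@@H]1[C@](C)(CO)[C@H](O)CC[C@@]1(C)C(C)=O | intermediate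
16 | 3,19-O-isopropylidene acetal of 15 (2,2-dimethyl-1,3-dioxane across O3 and O19) | CON(C)C(=O)C[C@@H]1[C@]2(C)COC(C)(C)O[C@@H]2CC[C@@]1(C)C(C)=O | intermediate
17 | 3,19-(isopropylidenedioxy)-4,10-dimethyl-trans-decalin-7,9-dione (labdane numbering) | O=C1C[C@@H]2[C@]3(C)COC(C)(C)O[C@@H]3CC[C@@]2(C)C(=O)C1 | intermediate
18 | 7-methoxy-3,19-(isopropylidenedioxy)-4,10-dimethyl-trans-octal-7-en-9-one | COC=1C[C@@H]2[C@]3(C)COC(C)(C)O[C@@H]3CC[C@@]2(C)C(=O)C=1 | intermediate
19 | (1,3-dioxolan-2-ylmethyl)magnesium bromide | Br[Mg]CC1OCCO1 | starting material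
20 | 9-hydroxy-9-(1,3-dioxolan-2-ylmethyl) adduct of 18 (carbinol configuration not controlled, lost on hydrolysis) | COC=1C[C@@H]2[C@]3(C)COC(C)(C)O[C@@H]3CC[C@@]2(C)C(O)(CC4OCCO4)C=1 | intermediate
21 | 9-(1,3-dioxolan-2-ylmethyl)-3,19-(isopropylidenedioxy)-4,10-dimethyl-trans-octal-8-en-7-one | O=C1C[C@@H]2[C@]3(C)COC(C)(C)O[C@@H]3CC[C@@]2(C)C(CC4OCCO4)=C1 | intermediate
22 | lithium C7–C8 enolate of the C9–H ketone (arm at C9 equatorial) | C1=C(O[Li])C[C@@H]2[C@]3(C)COC(C)(C)O[C@@H]3CC[C@@]2(C)[C@@H]1CC1OCCO1 | intermediate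
23 | 8-(hydroxymethyl)-9-(1,3-dioxolan-2-ylmethyl)-3,19-(isopropylidenedioxy)-4,10-dimethyl-trans-decalin-7-one (hydroxymethyl drawn equatorial) | OC[C@H]1C(=O)C[C@@H]2[C@]3(C)COC(C)(C)O[C@@H]3CC[C@@]2(C)[C@@H]1CC1OCCO1 | intermediate
24 | methanesulfonate of 23 | CS(=O)(=O)OC[C@H]1C(=O)C[C@@H]2[C@]3(C)COC(C)(C)O[C@@H]3CC[C@@]2(C)[C@@H]1CC1OCCO1 | intermediate
25 | 8-methylidene-9-(1,3-dioxolan-2-ylmethyl)-3,19-(isopropylidenedioxy)-4,10-dimethyl-trans-decalin-7-one | C=C1C(=O)C[C@@H]2[C@]3(C)COC(C)(C)O[C@@H]3CC[C@@]2(C)[C@@H]1CC1OCCO1 | intermediate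
26 | (7R)-8-methylidene-9-(1,3-dioxolan-2-ylmethyl)-3,19-(isopropylidenedioxy)-4,10-dimethyl-trans-decalin-7-ol | C=C1[C@H](O)C[C@@H]2[C@]3(C)COC(C)(C)O[C@@H]3CC[C@@]2(C)[C@@H]1CC1OCCO1 | intermediate
27 | (7R)-7-hydroxy-8-methylidene-3,19-(isopropylidenedioxy)-4,10-dimethyl-trans-decalin-9-ylacetaldehyde (C12 aldehyde) | C=C1[C@H](O)C[C@@H]2[C@]3(C)COC(C)(C)O[C@@H]3CC[C@@]2(C)[C@@H]1CC=O | intermediate
28 | (7R)-9-(2-hydroxyethyl)-8-methylidene-3,19-(isopropylidenedioxy)-4,10-dimethyl-trans-decalin-7-ol | C=C1[C@H](O)C[C@@H]2[C@]3(C)COC(C)(C)O[C@@H]3CC[C@@]2(C)[C@@H]1CCO | intermediate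
29 | (7R)-9-(2-iodoethyl)-8-methylidene-3,19-(isopropylidenedioxy)-4,10-dimethyl-trans-decalin-7-ol | C=C1[C@H](O)C[C@@H]2[C@]3(C)COC(C)(C)O[C@@H]3CC[C@@]2(C)[C@@H]1CCI | intermediate
30 | 3-bromodihydrofuran-2(3H)-one (α-bromo-γ-butyrolactone) | O=C1OCCC1Br | starting material
31 | benzenethiol | Sc1ccccc1 | starting material
32 | 3-(phenylsulfanyl)dihydrofuran-2(3H)-one (racemic) | O=C1OCCC1Sc1ccccc1 | intermediate
33 | lithium enolate of 32 | [Li]OC1=C(Sc2ccccc2)CCO1 | intermediate
34 | 3-[2-(decalinyl)ethyl]-3-(phenylsulfanyl)dihydrofuran-2(3H)-one (decalinyl = the (7R)-7-hydroxy-8-methylidene 3,19-acetonide unit of 29; both C13 epimers) | C=C1[C@H](O)C[C@@H]2[C@]3(C)COC(C)(C)O[C@@H]3CC[C@@]2(C)[C@@H]1CCC1(Sc2ccccc2)CCOC1=O | intermediate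
35 | sulfoxide of 34 | C=C1[C@H](O)C[C@@H]2[C@]3(C)COC(C)(C)O[C@@H]3CC[C@@]2(C)[C@@H]1CCC1(S(=O)c2ccccc2)CCOC1=O | intermediate
36 | 3,19-O-isopropylidene-7-hydroxy-14-deoxyandrographolide | C=C1[C@H](O)C[C@@H]2[C@]3(C)COC(C)(C)O[C@@H]3CC[C@@]2(C)[C@@H]1CCC1=CCOC1=O | intermediate
37 | 3-{2-[(1S,3R,4aS,5R,6R,8aS)-3,6-dihydroxy-5-(hydroxymethyl)-5,8a-dimethyl-2-methylidenedecahydronaphthalen-1-yl]ethyl}furan-2(5H)-one | C=C1[C@H](O)C[C@@H]2[C@](C)(CO)[C@H](O)CC[C@@]2(C)[C@@H]1CCC1=CCOC1=O | target

**Step count and risks**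

Total step count: 20. Longest linear sequence: 19 (steps 1–16 and 18–20); step 17 prepares the lactone fragment.

Steps most likely to fail:

Step 5. The risk is a shift of the ring methylene C2 in place of C5, or retro-aldol loss of formaldehyde from the free β-hydroxy ketone while it is bound to the Lewis acid. The fallback moves the rearrangement from the free carbinol to its silyl ether, so that the aldol is released in protected form. It sets out from 11: 1-(trimethylsilyl)imidazole in CH2Cl2 gives the tertiary trimethylsilyl ether of the epoxy alcohol F1. Catalytic Me3SiOTf in CH2Cl2 at −78 °C then induces the same anti 1,2-shift, the silyl group passing from the carbinol oxygen to the epoxide oxygen, and gives the 19-O-trimethylsilyl ether of the ring A ketone F2. Citric acid in methanol removes the silyl group and the route is rejoined at 12.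

Step 4. The risk is poor or reversed facial selectivity in the directed epoxidation, because the size difference between C2 and C5 that the A(1,2) argument relies on may be too small; the wrong oxirane epimer would carry through to C4. The fallback builds the oxirane by C–C bond formation at a carbonyl instead of oxygen transfer to an alkene. It sets out from 8: 1-ethoxyvinyllithium (from ethyl vinyl ether and t-BuLi) with LaCl3·2LiCl in THF at −78 °C adds to the ketone on the same face as in step 3 and gives the 1-ethoxyvinyl carbinol F3. Aqueous oxalic acid hydrolyses the enol ether to the α-hydroxy methyl ketone F4. Dimethylsulfonium methylide (trimethylsulfonium iodide, KN(SiMe3)2, THF/DMSO, 0 °C; Corey–Chaykovsky epoxidation) then transfers methylene to the acetyl carbonyl. Under non-chelating conditions the polar Felkin–Anh model (C3–O anti to the incoming ylide, approach past the smaller C2) predicts the same (2S)-oxirane, and the route is rejoined at 11.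

Step 12. The risk is proton exchange between the lithium enolate and the hydroxymethylated product, or polymerisation of formaldehyde, either of which would erode conversion and the regiochemical fidelity of the enolate. The fallback replaces direct aldol trapping by aminomethylation of a silyl enol ether. It sets out from 21: after the same Li/NH3 reduction the enolate is silylated (Me3SiCl, Et3N) to the trimethylsilyl enol ether F5. Dimethylmethyleneammonium iodide (Eschenmoser's salt) in CH2Cl2 gives the 8-(dimethylaminomethyl) ketone F6. Methyl iodide converts it into the trimethylammonium iodide F7, which eliminates on stirring with NaHCO3, and the route is rejoined at 25, bypassing 23 and 24.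

**Further compounds**

F1 | step 5 | trimethylsilyl ether of epoxy alcohol 11 | C[C@]1(CO1)[C@@]2(O[Si](C)(C)C)CC[C@@](C)(C(=C)[Si](C)(C)C)[C@@H]2CC(=O)N(C)OC
F2 | step 5 | 19-O-trimethylsilyl ether of ring A ketone 12 | CON(C)C(=O)C[C@@H]1[C@](C)(CO[Si](C)(C)C)C(=O)CC[C@@]1(C)C(=C)[Si](C)(C)C
F3 | step 4 | 2-[(1S,2R,5R)-5-(1-ethoxyethenyl)-5-hydroxy-2-methyl-2-[1-(trimethylsilyl)ethenyl]cyclopentyl]-N-methoxy-N-methylacetamide | CCOC(=C)[C@@]1(O)CC[C@@](C)(C(=C)[Si](C)(C)C)[C@@H]1CC(=O)N(C)OC
F4 | step 4 | 2-[(1S,2R,5R)-5-acetyl-5-hydroxy-2-methyl-2-[1-(trimethylsilyl)ethenyl]cyclopentyl]-N-methoxy-N-methylacetamide | CC(=O)[C@@]1(O)CC[C@@](C)(C(=C)[Si](C)(C)C)[C@@H]1CC(=O)N(C)OC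
F5 | step 12 | trimethylsilyl enol ether (C7–O–Si, C7=C8) of the C9–H ketone | C1=C(O[Si](C)(C)C)C[C@@H]2[C@]3(C)COC(C)(C)O[C@@H]3CC[C@@]2(C)[C@@H]1CC1OCCO1
F6 | step 12 | 8-(dimethylaminomethyl)-9-(1,3-dioxolan-2-ylmethyl)-3,19-(isopropylidenedioxy)-4,10-dimethyl-trans-decalin-7-one | CN(C)C[C@H]1C(=O)C[C@@H]2[C@]3(C)COC(C)(C)O[C@@H]3CC[C@@]2(C)[C@@H]1CC1OCCO1
F7 | step 12 | trimethylammonium iodide of F6 | C[N+](C)(C)C[C@H]1C(=O)C[C@@H]2[C@]3(C)COC(C)(C)O[C@@H]3CC[C@@]2(C)[C@@H]1CC1OCCO1.[I-]
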